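The target is a diarylmethane in which C6 of ring A (ortho to the bridging CH2) and C4' of ring B (para to it) each carry a 2-(4-hydroxy-3-methoxyphenyl)ethyl arm. Both aryl C–CH2 bonds are cut at once; each arm is then the primary radical left when dihydroferulic acid loses CO2. A single nickel-electrocatalytic decarboxylative arylation joins two molecules of the O-benzyl dihydroferulic N-(acyloxy)phthalimide ester to a bis-O-benzyl dibromodiarylmethane carrying bromine at exactly those two carbons. The dibromide is built from a benzophenone whose carbonyl directs both ortho O-demethylations, and one hydrogenolysis finally frees the four phenols.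

Key step: step 9

Remark: the target has no stereocentre, and the only one on the route (the carbinol carbon made in step 2, racemic) is erased in step 3; species that have undergone only part of the twofold or fourfold reactions in steps 4, 6, 9 and 10 converge on the named product and are not numbered.

Step 1
Reactants: 1 1-bromo-3,5-dimethoxybenzene
Product: 2 1-bromo-2-iodo-3,5-dimethoxybenzene
Conditions: N-iodosuccinimide (1.05 equiv), MeCN, rt, dark
Reagents that add atoms: N-iodosuccinimide, O=C1CCC(=O)N1I
Why: Electrophilic aromatic iodination should go to the position ortho to bromine and para to one methoxy group (C2 and C6 are equivalent), which is activated by both ethers and less crowded than C4 between the two methoxy groups.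

Step 2
Reactants: 2 1-bromo-2-iodo-3,5-dimethoxybenzene; 3 4-bromo-2,6-dimethoxybenzaldehyde
Product: 5 (2-bromo-4,6-dimethoxyphenyl)(4-bromo-2,6-dimethoxyphenyl)methanol (racemic), via (2-bromo-4,6-dimethoxyphenyl)magnesium chloride 4 (not isolated)
Conditions: iPrMgCl·LiCl (1.1 equiv), THF, −30 °C; then 3, −30 → 0 °C; aq. NH4Cl
Reagents that add atoms: none
Why: Iodine–magnesium exchange is much faster at C–I than at C–Br, the ortho-bromo arylmagnesium species should not eliminate to an aryne at these temperatures, and Grignard 1,2-addition to the aldehyde gives the diaryl carbinol, whose single stereocentre is formed without control (racemate) and is removed in step 3.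

Step 3
Reactants: 5 (2-bromo-4,6-dimethoxyphenyl)(4-bromo-2,6-dimethoxyphenyl)methanol
Product: 6 (2-bromo-4,6-dimethoxyphenyl)(4-bromo-2,6-dimethoxyphenyl)methanone
Conditions: Dess–Martin periodinane (1.3 equiv), CH2Cl2, rt
Reagents that add atoms: none
Why: Dess–Martin oxidation of a secondary bis-benzylic alcohol is mild and neutral and should leave the aryl bromides and the electron-rich rings untouched.

Step 4
Reactants: 6 (2-bromo-4,6-dimethoxyphenyl)(4-bromo-2,6-dimethoxyphenyl)methanone
Product: 7 (2-bromo-6-hydroxy-4-methoxyphenyl)(4-bromo-2-hydroxy-6-methoxyphenyl)methanone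
Conditions: BCl3 (1 M in CH2Cl2, 4 equiv), CH2Cl2, −78 → 0 °C; then H2O
Reagents that add atoms: none
Why: Chelation-directed ether cleavage, in which BCl3 bound to the carbonyl oxygen activates only a methoxy group that can close a six-membered chelate, should remove the single ortho methyl ether of ring A and one of the two equivalent ortho methyl ethers of ring B, while the para methoxy of ring A has no carbonyl assistance and the second ortho methoxy of ring B is turned away from the carbonyl once the first boron aryloxide chelate has formed.

Step 5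
Reactants: 7 (2-bromo-6-hydroxy-4-methoxyphenyl)(4-bromo-2-hydroxy-6-methoxyphenyl)methanone
Product: 8 3-bromo-2-(4-bromo-2-hydroxy-6-methoxybenzyl)-5-methoxyphenol
Conditions: Et3SiH (4 equiv), CF3CO2H/CH2Cl2 (1:2), 0 °C → rt
Reagents that add atoms: none
Why: Ionic hydrogenation of a diaryl ketone (protonation, hydride transfer, ionisation of the benzhydrol to a cation stabilised by the ortho and para oxygen donors, second hydride transfer) should give the methylene compound without touching the aryl bromides or methyl ethers.

Step 6
Reactants: 8 3-bromo-2-(4-bromo-2-hydroxy-6-methoxybenzyl)-5-methoxyphenol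
Product: 9 1-benzyloxy-3-bromo-2-(2-benzyloxy-4-bromo-6-methoxybenzyl)-5-methoxybenzene (core dibromide)
Conditions: BnBr (2.4 equiv), K2CO3 (3 equiv), DMF, rt → 50 °C
Reagents that add atoms: benzyl bromide, BrCc1ccccc1
Why: Williamson ether synthesis at both phenols should proceed cleanly because no other acidic or electrophilic site is present.

Step 7
Reactants: 10 dihydroferulic acid, 3-(4-hydroxy-3-methoxyphenyl)propanoic acid
Product: 12 3-(4-benzyloxy-3-methoxyphenyl)propanoic acid, via benzyl 3-(4-benzyloxy-3-methoxyphenyl)propanoate 11 (not isolated)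
Conditions: BnBr (2.3 equiv), K2CO3 (3 equiv), DMF, 60 °C; then 2 M NaOH aq., MeOH, 60 °C; then HCl aq. to pH 2
Reagents that add atoms: benzyl bromide, BrCc1ccccc1
Why: Williamson benzylation of phenoxide and carboxylate followed by saponification of the benzyl ester in the same flask should leave only the base-stable benzyl aryl ether.

Step 8
Reactants: 12 3-(4-benzyloxy-3-methoxyphenyl)propanoic acid; 13 N-hydroxyphthalimide
Product: 14 1,3-dioxoisoindolin-2-yl 3-(4-benzyloxy-3-methoxyphenyl)propanoate (N-(acyloxy)phthalimide ester)
Conditions: N,N'-diisopropylcarbodiimide (1.1 equiv), DMAP (10 mol %), CH2Cl2, rt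
Reagents that add atoms: none
Why: Steglich-type carbodiimide esterification of an unhindered primary-alkyl carboxylic acid with N-hydroxyphthalimide is the standard entry to redox-active esters.

Step 9
Reactants: 9 1-benzyloxy-3-bromo-2-(2-benzyloxy-4-bromo-6-methoxybenzyl)-5-methoxybenzene; 14 1,3-dioxoisoindolin-2-yl 3-(4-benzyloxy-3-methoxyphenyl)propanoate (two equivalents consumed, four used)
Product: 15 1-benzyloxy-2-{2-benzyloxy-4-[2-(4-benzyloxy-3-methoxyphenyl)ethyl]-6-methoxybenzyl}-3-[2-(4-benzyloxy-3-methoxyphenyl)ethyl]-5-methoxybenzene (tetra-O-benzyl target)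
Conditions: NiBr2(dme) (20 mol %), 4,4'-di-tert-butyl-2,2'-bipyridine (24 mol %), AgNO3 (0.3 equiv), LiCl, NMP, Mg anode / reticulated vitreous carbon cathode, undivided cell, constant current, rt, argon; 14 (4 equiv) added in two portions
Reagents that add atoms: none
Why: Cathodic reduction converts the divalent nickel bipyridine complex into zerovalent nickel, which inserts into a C–Br bond of 9, while single-electron reduction of 14 (at the silver-coated cathode or by low-valent nickel) cleaves the N–O bond and expels CO2 and phthalimide anion to leave the primary 2-(4-benzyloxy-3-methoxyphenyl)ethyl radical. Capture of this radical by the arylnickel bromide gives an aryl(alkyl) trivalent nickel species whose reductive elimination forges the aryl C–CH2 bond, and the cycle repeats at the second bromide. The closest known reaction type is the nickel-electrocatalytic decarboxylative arylation of N-(acyloxy)phthalimide esters with aryl bromides, a reductive cross-electrophile coupling. No ring is closed and no stereocentre is created. The step needs cross-coupling to win over biaryl and bibenzyl homocoupling and over protodebromination at both sites: each bromine sits meta to the two alkoxy groups of its ring (so oxidative addition is not slowed by resonance donation), the primary radical has no fast rearrangement or fragmentation channel, and the ester is supplied in excess and in portions at a low constant current so that radicals form no faster than arylnickel can trap them. The unhindered ring B bromide (para to the bridge) should react first and the ring A bromide (ortho to the bridging CH2) second, which the compact bipyridine ligand sphere should tolerate.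

Step 10
Reactants: 15 tetra-O-benzyl target
Product: 16 3-[2-(4-hydroxy-3-methoxyphenyl)ethyl]-2-{2-hydroxy-4-[2-(4-hydroxy-3-methoxyphenyl)ethyl]-6-methoxybenzyl}-5-methoxyphenol (CNP0079001.0)
Conditions: H2 (1 atm), 10% Pd/C, EtOAc/MeOH (1:1), rt
Reagents that add atoms: none
Why: Catalytic hydrogenolysis should cleave the four benzyl aryl ethers to toluene while the methyl ethers, the diarylmethane bridge and the two bibenzyl chains are inert.

Compound list
1 | 1-bromo-3,5-dimethoxybenzene | COc1cc(Br)cc(OC)c1 | starting material
2 | 1-bromo-2-iodo-3,5-dimethoxybenzene | COc1cc(OC)c(I)c(Br)c1 | intermediate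
3 | 4-bromo-2,6-dimethoxybenzaldehyde | COc1cc(Br)cc(OC)c1C=O | starting material
4 | (2-bromo-4,6-dimethoxyphenyl)magnesium chloride (formed in situ) | COc1cc(OC)c([Mg]Cl)c(Br)c1 | intermediate
5 | (2-bromo-4,6-dimethoxyphenyl)(4-bromo-2,6-dimethoxyphenyl)methanol, racemic | COc1cc(OC)c(C(O)c2c(OC)cc(Br)cc2OC)c(Br)c1 | intermediate
6 | (2-bromo-4,6-dimethoxyphenyl)(4-bromo-2,6-dimethoxyphenyl)methanone | COc1cc(OC)c(C(=O)c2c(OC)cc(Br)cc2OC)c(Br)c1 | intermediate
7 | (2-bromo-6-hydroxy-4-methoxyphenyl)(4-bromo-2-hydroxy-6-methoxyphenyl)methanone | COc1cc(O)c(C(=O)c2c(O)cc(Br)cc2OC)c(Br)c1 | intermediate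
8 | 3-bromo-2-(4-bromo-2-hydroxy-6-methoxybenzyl)-5-methoxyphenol | COc1cc(O)c(Cc2c(O)cc(Br)cc2OC)c(Br)c1 | intermediate
9 | 1-benzyloxy-3-bromo-2-(2-benzyloxy-4-bromo-6-methoxybenzyl)-5-methoxybenzene | COc1cc(OCc2ccccc2)c(Cc2c(OCc3ccccc3)cc(Br)cc2OC)c(Br)c1 | intermediate
10 | dihydroferulic acid, 3-(4-hydroxy-3-methoxyphenyl)propanoic acid | COc1cc(CCC(=O)O)ccc1O | starting material
11 | benzyl 3-(4-benzyloxy-3-methoxyphenyl)propanoate (formed in situ) | COc1cc(CCC(=O)OCc2ccccc2)ccc1OCc1ccccc1 | intermediate
12 | 3-(4-benzyloxy-3-methoxyphenyl)propanoic acid | COc1cc(CCC(=O)O)ccc1OCc1ccccc1 | intermediate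
13 | N-hydroxyphthalimide | O=C1c2ccccc2C(=O)N1O | starting material
14 | 1,3-dioxoisoindolin-2-yl 3-(4-benzyloxy-3-methoxyphenyl)propanoate | O=C(CCc1ccc(OCc2ccccc2)c(OC)c1)ON1C(=O)c2ccccc2C1=O | intermediate
15 | 1-benzyloxy-2-{2-benzyloxy-4-[2-(4-benzyloxy-3-methoxyphenyl)ethyl]-6-methoxybenzyl}-3-[2-(4-benzyloxy-3-methoxyphenyl)ethyl]-5-methoxybenzene | COc1cc(OCc2ccccc2)c(Cc2c(OCc3ccccc3)cc(CCc3ccc(OCc4ccccc4)c(OC)c3)cc2OC)c(CCc2ccc(OCc3ccccc3)c(OC)c2)c1 | intermediate
16 | 3-[2-(4-hydroxy-3-methoxyphenyl)ethyl]-2-{2-hydroxy-4-[2-(4-hydroxy-3-methoxyphenyl)ethyl]-6-methoxybenzyl}-5-methoxyphenol (CNP0079001.0) | COc1cc(O)c(Cc2c(O)cc(CCc3ccc(O)c(OC)c3)cc2OC)c(CCc2ccc(O)c(OC)c2)c1 | target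

Total step count: 10. Longest linear sequence: 8 steps (steps 1–6, 9 and 10, from 1-bromo-3,5-dimethoxybenzene).

Steps most likely to fail

Step 9. What may go wrong: the alkyl radicals dimerise or are reduced, and the arylnickel species is protonated or homocoupled faster than it is alkylated, above all at the crowded ring A bromide, so that the second arm is not attached. The fallback sets out from dibromide 9 and comes back at 15. Commercial 2-methoxy-4-vinylphenol would be benzylated (BnBr, K2CO3, DMF, rt) to 1-benzyloxy-2-methoxy-4-vinylbenzene F1. Anti-Markovnikov hydroboration with 9-borabicyclo[3.3.1]nonane (THF, 0 °C → rt) would give 9-[2-(4-benzyloxy-3-methoxyphenyl)ethyl]-9-borabicyclo[3.3.1]nonane F2. A twofold B-alkyl Suzuki–Miyaura coupling of 9 with F2 (PdCl2(dppf), aq. K3PO4, THF/DMF, 65 °C) would then form the same two aryl–CH2 bonds by a two-electron transmetalation pathway and deliver 15, which continues with step 10.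

Step 4. What may go wrong: ether cleavage stops after the first ring once its boron aryloxide ties up the carbonyl, or a second methyl ether of ring B is lost, so that the two rings are not each demethylated exactly once. The fallback sets out from aldehyde 3 and comes back at 7; it differentiates ring B before the rings are joined. BCl3 (1.2 equiv, CH2Cl2, −78 → 0 °C) would cleave one of the two equivalent ortho methyl ethers of 3 to give 4-bromo-2-hydroxy-6-methoxybenzaldehyde F3. Benzylation (BnBr, K2CO3, DMF) would give 2-benzyloxy-4-bromo-6-methoxybenzaldehyde F4. Addition of Grignard reagent 4 (generated from 2 as in step 2) would give racemic (2-benzyloxy-4-bromo-6-methoxyphenyl)(2-bromo-4,6-dimethoxyphenyl)methanol F5, and Dess–Martin oxidation would give (2-benzyloxy-4-bromo-6-methoxyphenyl)(2-bromo-4,6-dimethoxyphenyl)methanone F6. BCl3 with pentamethylbenzene as cation scavenger (CH2Cl2, −78 → 0 °C) would then remove the benzyl group of ring B and the one chelating methyl ether of ring A, giving 7.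

Step 5. What may go wrong: the electron-rich benzhydryl cation fragments in acid by C–C cleavage (retro-Friedel–Crafts), or reduction stops at the benzhydrol. The fallback sets out from 7 and comes back at 8; it replaces the cationic pathway by a base-mediated one. Ethyl chloroformate and Et3N (THF, 0 °C) would convert 7 into 3-bromo-2-(4-bromo-2-ethoxycarbonyloxy-6-methoxybenzoyl)-5-methoxyphenyl ethyl carbonate F7. NaBH4 in THF/H2O (0 °C → rt) would reduce the ketone; the alkoxide takes over a neighbouring carbonate, ethyl carbonate is expelled to give an ortho-quinone methide, and a second hydride adds to it. Aqueous NaOH work-up cleaves the remaining carbonate and gives 8.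

Further compounds
F1 | step 9 | 1-benzyloxy-2-methoxy-4-vinylbenzene | C=Cc1ccc(OCc2ccccc2)c(OC)c1
F2 | step 9 | 9-[2-(4-benzyloxy-3-methoxyphenyl)ethyl]-9-borabicyclo[3.3.1]nonane | COc1cc(CCB2C3CCCC2CCC3)ccc1OCc1ccccc1
F3 | step 4 | 4-bromo-2-hydroxy-6-methoxybenzaldehyde | COc1cc(Br)cc(O)c1C=O
F4 | step 4 | 2-benzyloxy-4-bromo-6-methoxybenzaldehyde | COc1cc(Br)cc(OCc2ccccc2)c1C=O
F5 | step 4 | (2-benzyloxy-4-bromo-6-methoxyphenyl)(2-bromo-4,6-dimethoxyphenyl)methanol, racemic | COc1cc(OC)c(C(O)c2c(OCc3ccccc3)cc(Br)cc2OC)c(Br)c1
F6 | step 4 | (2-benzyloxy-4-bromo-6-methoxyphenyl)(2-bromo-4,6-dimethoxyphenyl)methanone | COc1cc(OC)c(C(=O)c2c(OCc3ccccc3)cc(Br)cc2OC)c(Br)c1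
F7 | step 5 | 3-bromo-2-(4-bromo-2-ethoxycarbonyloxy-6-methoxybenzoyl)-5-methoxyphenyl ethyl carbonate | CCOC(=O)Oc1cc(OC)cc(Br)c1C(=O)c1c(OC(=O)OCC)cc(Br)cc1OC
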